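**Assumption:** the target has no stereocenters, so there is no enantiomer issue. Phloroglucinol, benzyl bromide and 3,4,5-trimethoxyphenylacetic acid are taken as commercial.

**Target check:** The target is the isoflavone 5,7-dihydroxy-6,3',4',5'-tetramethoxyisoflavone. It has a chromone core with 3-aryl, 5-OH, 6-OMe and 7-OH, and a 3,4,5-trimethoxyphenyl B ring.

## Retrosynthesis
1. The pyranone C2 comes from a one-carbon formylative cyclization (DMF/BF3/MsCl) of the 2'-hydroxydeoxybenzoin 7.
2. Deoxybenzoin 7 comes from BF3-mediated C-acylation of 2-methoxyphloroglucinol (5) with 3,4,5-trimethoxyphenylacetic acid (6). The two free ring positions of 5 are equivalent, so acylation gives one regioisomer.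
3. Triol 5 is made from phloroglucinol by tribenzylation, C-2 hydroxylation by lithiation/borylation/oxidation, O-methylation and hydrogenolysis. This gives the 6-OMe, 5,7-diOH pattern without any selective demethylation.
4. Ring order: A ring (already aromatic) → ketone-linked A/B deoxybenzoin → pyranone C ring.

## Route

**Step 1**
Reactants: 1 phloroglucinol
Product: 2 1,3,5-tris(benzyloxy)benzene
Conditions: BnBr (3.3 equiv), K2CO3, DMF, rt
Reagents that add atoms: benzyl bromide, BrCc1ccccc1
Why: Williamson O-alkylation of all three phenols masks them as benzyl ethers that can later be removed under neutral conditions. The benzyl groups also direct lithiation to the position between two of them.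

**Step 2**
Reactants: 2 1,3,5-tris(benzyloxy)benzene
Product: 3 2,4,6-tris(benzyloxy)phenol
Conditions: (i) n-BuLi, THF, 0 °C to rt; (ii) B(OMe)3, –78 °C to rt; (iii) 30% H2O2, aq. NaOH, 0 °C
Reagents that add atoms: hydrogen peroxide, OO (supplies the phenol O); trimethyl borate, COB(OC)OC (boron carrier, not retained)
Why: Directed ortho-metalation occurs at C-2, between two OBn groups. The aryl boronate is then oxidized to the phenol (oxidative C–B to C–O conversion). The new O becomes the 6-OMe oxygen.

**Step 3**
Reactants: 3 2,4,6-tris(benzyloxy)phenol
Product: 4 1,3,5-tris(benzyloxy)-2-methoxybenzene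
Conditions: MeI, K2CO3, acetone, reflux
Reagents that add atoms: methyl iodide, CI
Why: Williamson O-methylation of the only free phenol installs the future 6-OMe.

**Step 4**
Reactants: 4 1,3,5-tris(benzyloxy)-2-methoxybenzene
Product: 5 2-methoxybenzene-1,3,5-triol (2-methoxyphloroglucinol)
Conditions: H2 (1 atm), 10% Pd/C, EtOAc/MeOH, rt; filter under N2 and use immediately
Reagents that add atoms: none (the benzyl groups leave as toluene)
Why: Catalytic hydrogenolysis removes the three benzyl ethers but leaves the aryl methyl ether.

**Step 5**
Reactants: 5 2-methoxybenzene-1,3,5-triol; 6 3,4,5-trimethoxyphenylacetic acid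
Product: 7 1-(2,4,6-trihydroxy-3-methoxyphenyl)-2-(3,4,5-trimethoxyphenyl)ethan-1-one
Conditions: BF3·OEt2 (neat, excess), 80 °C, 2 h; then aq. NaOAc workup
Reagents that add atoms: none (the acid is reactant 6; BF3 is not retained)
Why: BF3 activates the carboxylic acid for Friedel–Crafts C-acylation of the phloroglucinol-type ring (the Hoesch-type ketone synthesis used for genistein-type deoxybenzoins). Acylation at C-4 or C-6 of 5 gives the same product, so regiochemistry is unambiguous. The ketone is stabilized as a BF2 chelate, which prevents over-acylation.

**Step 6**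
Reactants: 7 deoxybenzoin
Product: 8 5,7-dihydroxy-6,3',4',5'-tetramethoxyisoflavone
Conditions: BF3·OEt2, DMF, MsCl, 50 to 80 °C; then aq. workup
Reagents that add atoms: N,N-dimethylformamide, CN(C)C=O (supplies the C-2 carbon). MsCl, CS(=O)(=O)Cl, only activates DMF and is not retained.
Why: A Vilsmeier-type C-formylation of the ketone α-carbon is followed by cyclodehydration of the 2'-OH onto the formyl carbon, a one-pot isoflavone synthesis (Wähälä conditions). Ring closure through the less hindered 6'-OH (the one not flanked by OMe) is assumed to give the 6-OMe isomer rather than the 8-OMe isomer. This must be confirmed by NMR (H-8 singlet; HMBC from 6-OMe to C-6). There is no stereocenter to set.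

## Self-check
- **Target match:** 8 has a chromone core, 3-aryl, 5-OH, 6-OMe, 7-OH, H-8 and a 3',4',5'-(OMe)3 B ring, which matches the target SMILES.
- **Atom balance:** 7 is C18H20O8, and adding one carbon from DMF with loss of water gives C19H18O8, the target formula.
- **Functional-group survival:** The aryl methyl ethers survive BF3·OEt2 at 80 °C, and the benzyl groups are removed before any Lewis acid is used.
- **Stereochemistry:** The target is achiral and no stereocenter is created anywhere in the route.

## Compound list
1 | phloroglucinol | Oc1cc(O)cc(O)c1 | starting material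
2 | 1,3,5-tris(benzyloxy)benzene | c1ccc(COc2cc(OCc3ccccc3)cc(OCc3ccccc3)c2)cc1 | intermediate
3 | 2,4,6-tris(benzyloxy)phenol | Oc1c(OCc2ccccc2)cc(OCc2ccccc2)cc1OCc1ccccc1 | intermediate
4 | 1,3,5-tris(benzyloxy)-2-methoxybenzene | COc1c(OCc2ccccc2)cc(OCc2ccccc2)cc1OCc1ccccc1 | intermediate
5 | 2-methoxybenzene-1,3,5-triol | COc1c(O)cc(O)cc1O | intermediate
6 | 3,4,5-trimethoxyphenylacetic acid | COc1cc(CC(=O)O)cc(OC)c1OC | starting material
7 | 1-(2,4,6-trihydroxy-3-methoxyphenyl)-2-(3,4,5-trimethoxyphenyl)ethan-1-one | COc1c(O)cc(O)c(C(=O)Cc2cc(OC)c(OC)c(OC)c2)c1O | intermediate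
8 | 5,7-dihydroxy-6,3',4',5'-tetramethoxyisoflavone (achiral) | COc1cc(-c2coc3cc(O)c(OC)c(O)c3c2=O)cc(OC)c1OC | target

**Total steps:** 6. **Longest linear sequence:** 6 steps (phloroglucinol to 8).

## Three steps most likely to fail
1. **Step 2 (lithiation/borylation/oxidation of the tribenzyl ether).** Benzylic deprotonation or Wittig rearrangement may compete with ring lithiation. Fallback: a different approach, Vilsmeier formylation of 2 to the 2,4,6-tris(benzyloxy)benzaldehyde, then Dakin (mCPBA Baeyer–Villiger, then hydrolysis) oxidation to phenol 3.
2. **Step 6 (regioselectivity of cyclization, 6-OMe vs 8-OMe, and competing A-ring formylation).** Fallback: lock the regiochemistry by building the A ring from 3,5-bis(benzyloxy)-4-methoxyphenol, made from 3,5-dihydroxy-4-methoxybenzaldehyde by benzylation and Dakin oxidation. Only one free OH then exists for ring closure. Hoesch acylation with 3,4,5-trimethoxyphenylacetonitrile/ZnCl2, formylative cyclization and a final H2/Pd-C debenzylation complete the route.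
3. **Steps 4 to 5 (air-sensitive triol 5 and its acylation).** Oxidative decomposition or poor conversion is possible. Fallback: replace the acid/BF3 acylation with a Hoesch reaction using 3,4,5-trimethoxyphenylacetonitrile, ZnCl2 and HCl in ether on freshly generated 5. Alternatively, build the A ring from the benzylated phenol above and acylate it with ZnCl2.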